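**Retrosynthetic overview**
- The strategy rests on the C13 ketone of the 14-membered carbocycle: it stands 1,4 to both the C10 ketone and the ester carbon on C1, so C13 must enter as a nucleophile. It is carried as a nitronate and unmasked by a Nef reaction.
- The only ring is closed last, at C9–C10, by Nozaki–Hiyama–Kishi addition of the C9 vinyl iodide to the C10 aldehyde, followed by oxidation to the enone.
- The open chain comes from a one-pot three-component union: the nitronate of the C10–C13 nitro acetal adds to methyl 2-(diethoxyphosphoryl)acrylate (C13–C14), and the resulting phosphonate olefinates the C2–C9 iodo-glyoxal (C1=C2).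
- The nitro acetal comes from organocatalytic addition of nitromethane to 4-methylpent-2-enal (sets C12). The iodo-glyoxal comes from geranyl acetate by Stork–Zhao olefination and diazoketone oxidation.

Key step: step 12

Assumption: C13 (nitro) in 18 and 19 and C10 (carbinol) in 22 are carried as epimer mixtures because both end as ketones; the facial sense in step 1 is assigned from the usual shielding model of the prolinol silyl ether.

**Route**

Step 1
Reactants: 1 (E)-4-methylpent-2-enal; 2 nitromethane
Product: 3 (R)-4-methyl-3-(nitromethyl)pentanal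
Conditions: (R)-2-[diphenyl(trimethylsilyloxy)methyl]pyrrolidine (10 mol%), PhCO2H (20 mol%), MeNO2 (3 equiv), MeOH, rt
Reagents that add atoms: none
Why: Iminium-ion organocatalysis (Hayashi–Jørgensen conjugate addition of nitromethane): the diphenyl(silyloxy)methyl group of the R catalyst shields one face of the E-iminium of 1, so the nitronate should add to C12 from the open face and set the R configuration.

Step 2
Reactants: 3 (R)-4-methyl-3-(nitromethyl)pentanal
Product: 4 (R)-1,1-dimethoxy-4-methyl-3-(nitromethyl)pentane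
Conditions: HC(OMe)3, p-TsOH (cat.), MeOH, rt
Reagents that add atoms: trimethyl orthoformate, COC(OC)OC; methanol, CO
Why: Acid-catalysed acetalisation with orthoformate as water scavenger masks the C10 aldehyde against the nitronate chemistry to come, and C12 is not α to the carbonyl so it cannot epimerise.

Step 3
Reactants: 5 methyl diethylphosphonoacetate
Product: 7 methyl 2-(diethoxyphosphoryl)acrylate, via hydroxymethyl phosphonate 6 (not isolated)
Conditions: (CH2O)n, piperidine (cat.), MeOH, reflux; then p-TsOH (cat.), toluene, reflux (−H2O), distil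
Reagents that add atoms: formaldehyde (as paraformaldehyde), C=O
Why: Piperidine-catalysed Knoevenagel-type hydroxymethylation of the phosphonoacetate followed by acid-catalysed dehydration is the standard preparation of 2-phosphonoacrylates.

Step 4
Reactants: 8 geranyl acetate
Product: 9 (E)-5-(3,3-dimethyloxiran-2-yl)-3-methylpent-2-en-1-yl acetate (racemic epoxide)
Conditions: mCPBA (1.0 equiv), NaHCO3, CH2Cl2, 0 °C
Reagents that add atoms: mCPBA, OOC(=O)c1cccc(Cl)c1
Why: Prilezhaev epoxidation should select the electron-rich 6,7-alkene because the 2,3-alkene is deactivated by the allylic acetoxy group, and the epoxide stereocentre is lost in the next step.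

Step 5
Reactants: 9 (E)-5-(3,3-dimethyloxiran-2-yl)-3-methylpent-2-en-1-yl acetate
Product: 10 (E)-3-methyl-6-oxohex-2-en-1-yl acetate
Conditions: H5IO6, THF/Et2O, 0 °C
Reagents that add atoms: none
Why: Periodic acid opens the epoxide and cleaves the resulting glycol in the same flask (glycol cleavage), releasing acetone and the aldehyde without touching the allylic acetate.

Step 6
Reactants: 10 (E)-3-methyl-6-oxohex-2-en-1-yl acetate
Product: 11 (2E,6Z)-7-iodo-3-methylocta-2,6-dien-1-yl acetate
Conditions: EtPPh3I, n-BuLi, THF, 0 °C; I2, −78 °C; NaN(SiMe3)2, −20 °C; then 10, −78 °C → rt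
Reagents that add atoms: ethyltriphenylphosphonium iodide, CC[P+](c1ccccc1)(c1ccccc1)c1ccccc1.[I-]; iodine, II
Why: Stork–Zhao olefination: the α-iodo ylide reacts under kinetic control to place iodine cis to the chain, which should give the Z trisubstituted vinyl iodide while the acetate is inert to the ylide at low temperature.

Step 7
Reactants: 11 (2E,6Z)-7-iodo-3-methylocta-2,6-dien-1-yl acetate
Product: 12 (2E,6Z)-7-iodo-3-methylocta-2,6-dien-1-ol
Conditions: K2CO3 (cat.), MeOH, rt
Reagents that add atoms: none
Why: Base-catalysed methanolysis (transesterification) of the acetate leaves the vinyl iodide and both alkenes untouched.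

Step 8
Reactants: 12 (2E,6Z)-7-iodo-3-methylocta-2,6-dien-1-ol
Product: 13 (2E,6Z)-7-iodo-3-methylocta-2,6-dienal
Conditions: MnO2, CH2Cl2, rt
Reagents that add atoms: none
Why: MnO2 oxidises the allylic alcohol selectively to the enal under neutral conditions that should preserve the 2E geometry.

Step 9
Reactants: 13 (2E,6Z)-7-iodo-3-methylocta-2,6-dienal
Product: 14 (2E,6Z)-7-iodo-3-methylocta-2,6-dienoic acid
Conditions: NaClO2, NaH2PO4, 2-methylbut-2-ene, t-BuOH/H2O, rt
Reagents that add atoms: sodium chlorite, [Na+].[O-]Cl=O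
Why: Pinnick oxidation with a hypochlorite scavenger converts the enal to the acid without attacking the alkenes or the vinyl iodide.

Step 10
Reactants: 14 (2E,6Z)-7-iodo-3-methylocta-2,6-dienoic acid
Product: 16 (3E,7Z)-1-diazo-8-iodo-4-methylnona-3,7-dien-2-one, via acid chloride 15 (not isolated)
Conditions: (COCl)2, DMF (cat.), CH2Cl2, 0 °C, concentrate; then CH2N2 (excess), Et2O, 0 °C
Reagents that add atoms: oxalyl chloride, O=C(Cl)C(=O)Cl (chlorine of 15 only); diazomethane, C=[N+]=[N-]
Why: Acylation of diazomethane by the acid chloride (first stage of the Arndt–Eistert sequence) is reliable for β,β-disubstituted enoyl chlorides because the hindered alkene resists dipolar cycloaddition, and excess diazomethane scavenges HCl.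

Step 11
Reactants: 16 (3E,7Z)-1-diazo-8-iodo-4-methylnona-3,7-dien-2-one
Product: 17 (3E,7Z)-8-iodo-4-methyl-2-oxonona-3,7-dienal
Conditions: dimethyldioxirane (1.05 equiv), acetone, −78 → 0 °C; evaporate, use crude at once
Reagents that add atoms: dimethyldioxirane, CC1(C)OO1
Why: Dioxirane oxidation of an α-diazoketone: oxygen transfer to the nucleophilic diazo carbon with loss of N2 should be far faster than epoxidation of the electron-poor enone or the iodoalkene, giving the anhydrous glyoxal.

Step 12
Reactants: 4 (R)-1,1-dimethoxy-4-methyl-3-(nitromethyl)pentane; 7 methyl 2-(diethoxyphosphoryl)acrylate; 17 (3E,7Z)-8-iodo-4-methyl-2-oxonona-3,7-dienal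
Product: 19 methyl (2E,5E,9Z)-2-[(3R)-5,5-dimethoxy-2-nitro-3-(propan-2-yl)pentyl]-10-iodo-6-methyl-4-oxoundeca-2,5,9-trienoate (C13 epimers), via nitro phosphonate 18 (not isolated)
Conditions: DBU (0.1 equiv), MeCN, 0 °C, slow addition of 7; then LiCl, 17, i-Pr2NEt, 0 °C → rt; NH4Cl quench
Reagents that add atoms: none
Why: Catalytic DBU generates the nitronate of 4, which adds in Michael fashion to the doubly activated acrylate 7 to form C13–C14, and proton transfer leaves the neutral α-substituted phosphonoacetate 18. LiCl then chelates 18 so that the weak amine base deprotonates it at C1, and the anion attacks the aldehyde of 17 and collapses through the oxaphosphetane to the C1=C2 alkene (Horner–Wadsworth–Emmons olefination under Masamune–Roush conditions). The closest known reaction type is the tandem Michael addition–Horner–Wadsworth–Emmons olefination of 2-phosphonoacrylates with nitroalkanes and aldehydes. No ring is closed; the C13 nitro centre forms without control and is erased by the Nef reaction, and C12 is not α to any carbonyl, so the basic steps cannot epimerise it. The step needs mono-addition of the primary nitronate, attack at the aldehyde and not the ketone of 17, and E geometry: branching at C12 and slow addition of 7 favour mono-addition, the glyoxal aldehyde is far more electrophilic than the conjugated ketone while any reversible Henry adduct is drained by the irreversible olefination, and the reversible addition stage of the olefination funnels to the alkene with the ester trans to the C3 acyl group.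

Step 13
Reactants: 19 methyl (2E,5E,9Z)-2-[(3R)-5,5-dimethoxy-2-nitro-3-(propan-2-yl)pentyl]-10-iodo-6-methyl-4-oxoundeca-2,5,9-trienoate
Product: 20 methyl (2E,5E,9Z)-2-[(3R)-5,5-dimethoxy-2-oxo-3-(propan-2-yl)pentyl]-10-iodo-6-methyl-4-oxoundeca-2,5,9-trienoate
Conditions: NaNO2, AcOH, DMSO, 35 °C
Reagents that add atoms: sodium nitrite, [Na+].[O-]N=O
Why: Nitrosative Nef reaction (Kornblum type): the nitronate is C-nitrosated to a pseudonitrole that collapses to the C13 ketone under weakly acidic, non-reducing and non-nucleophilic conditions that the 4-oxo-enoate, the vinyl iodide and C12 should tolerate, and any acetal lost early is simply the product of step 14.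

Step 14
Reactants: 20 methyl (2E,5E,9Z)-2-[(3R)-5,5-dimethoxy-2-oxo-3-(propan-2-yl)pentyl]-10-iodo-6-methyl-4-oxoundeca-2,5,9-trienoate
Product: 21 methyl (2E,5E,9Z)-2-[(3R)-2,5-dioxo-3-(propan-2-yl)pentyl]-10-iodo-6-methyl-4-oxoundeca-2,5,9-trienoate
Conditions: Amberlyst-15, acetone/H2O, rt
Reagents that add atoms: water, O
Why: Mild sulfonic-acid-resin hydrolysis of the dimethyl acetal frees the C10 aldehyde at room temperature, too mild to epimerise C12 or to dehydrate the γ-keto aldehyde to a furan.

Step 15
Reactants: 21 methyl (2E,5E,9Z)-2-[(3R)-2,5-dioxo-3-(propan-2-yl)pentyl]-10-iodo-6-methyl-4-oxoundeca-2,5,9-trienoate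
Product: 22 methyl (1E,4E,8Z,12R)-10-hydroxy-5,9-dimethyl-3,13-dioxo-12-(propan-2-yl)cyclotetradeca-1,4,8-triene-1-carboxylate (C10 epimers)
Conditions: CrCl2 (10 equiv), NiCl2 (cat.), degassed DMSO/THF, rt, 2 mM, syringe-pump addition of 21
Reagents that add atoms: none
Why: Nozaki–Hiyama–Kishi macrocyclisation: zerovalent nickel inserts into the C9–I bond with retention, transmetalation gives a trivalent vinylchromium that adds only to the aldehyde, closing the 14-membered ring at C9–C10 under high dilution, and the new C10 carbinol needs no control because it is oxidised next.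

Step 16
Reactants: 22 methyl (1E,4E,8Z,12R)-10-hydroxy-5,9-dimethyl-3,13-dioxo-12-(propan-2-yl)cyclotetradeca-1,4,8-triene-1-carboxylate
Product: 23 methyl sarcoate, methyl (1E,4E,8Z,12R)-5,9-dimethyl-3,10,13-trioxo-12-(propan-2-yl)cyclotetradeca-1,4,8-triene-1-carboxylate
Conditions: Dess–Martin periodinane, NaHCO3, CH2Cl2, 0 °C → rt
Reagents that add atoms: none
Why: Buffered Dess–Martin oxidation of the allylic alcohol (drawing any C10–O/C13 hemiketal through its open form) should give the C10 enone without isomerising the 8Z alkene or epimerising C12.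

**Compound list**
1 | (E)-4-methylpent-2-enal | CC(C)/C=C/C=O | starting material
2 | nitromethane | C[N+](=O)[O-] | starting material
3 | (R)-4-methyl-3-(nitromethyl)pentanal | O=CC[C@H](C(C)C)C[N+](=O)[O-] | intermediate
4 | (R)-1,1-dimethoxy-4-methyl-3-(nitromethyl)pentane | [O-][N+](=O)C[C@@H](C(C)C)CC(OC)OC | intermediate
5 | methyl diethylphosphonoacetate | COC(=O)CP(=O)(OCC)OCC | starting material
6 | methyl 2-(diethoxyphosphoryl)-3-hydroxypropanoate (racemic, not isolated) | COC(=O)C(CO)P(=O)(OCC)OCC | intermediate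
7 | methyl 2-(diethoxyphosphoryl)acrylate | C=C(C(=O)OC)P(=O)(OCC)OCC | intermediate
8 | geranyl acetate | CC(C)=CCC/C(C)=C/COC(C)=O | starting material
9 | (E)-5-(3,3-dimethyloxiran-2-yl)-3-methylpent-2-en-1-yl acetate (racemic) | CC(=O)OC/C=C(\C)CCC1OC1(C)C | intermediate
10 | (E)-3-methyl-6-oxohex-2-en-1-yl acetate | CC(=O)OC/C=C(\C)CCC=O | intermediate
11 | (2E,6Z)-7-iodo-3-methylocta-2,6-dien-1-yl acetate | CC(=O)OC/C=C(\C)CC/C=C(/C)I | intermediate
12 | (2E,6Z)-7-iodo-3-methylocta-2,6-dien-1-ol | OC/C=C(\C)CC/C=C(/C)I | intermediate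
13 | (2E,6Z)-7-iodo-3-methylocta-2,6-dienal | O=C/C=C(\C)CC/C=C(/C)I | intermediate
14 | (2E,6Z)-7-iodo-3-methylocta-2,6-dienoic acid | OC(=O)/C=C(\C)CC/C=C(/C)I | intermediate
15 | (2E,6Z)-7-iodo-3-methylocta-2,6-dienoyl chloride (not isolated) | O=C(Cl)/C=C(\C)CC/C=C(/C)I | intermediate
16 | (3E,7Z)-1-diazo-8-iodo-4-methylnona-3,7-dien-2-one | [N-]=[N+]=CC(=O)/C=C(\C)CC/C=C(/C)I | intermediate
17 | (3E,7Z)-8-iodo-4-methyl-2-oxonona-3,7-dienal | O=CC(=O)/C=C(\C)CC/C=C(/C)I | intermediate
18 | methyl (5R)-2-(diethoxyphosphoryl)-7,7-dimethoxy-4-nitro-5-(propan-2-yl)heptanoate (C2 and C4 epimers, not isolated) | COC(=O)C(P(=O)(OCC)OCC)CC([N+](=O)[O-])[C@@H](C(C)C)CC(OC)OC | intermediate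
19 | methyl (2E,5E,9Z)-2-[(3R)-5,5-dimethoxy-2-nitro-3-(propan-2-yl)pentyl]-10-iodo-6-methyl-4-oxoundeca-2,5,9-trienoate (nitro epimers) | COC(=O)/C(CC([N+](=O)[O-])[C@@H](C(C)C)CC(OC)OC)=C/C(=O)/C=C(\C)CC/C=C(/C)I | intermediate
20 | methyl (2E,5E,9Z)-2-[(3R)-5,5-dimethoxy-2-oxo-3-(propan-2-yl)pentyl]-10-iodo-6-methyl-4-oxoundeca-2,5,9-trienoate | COC(=O)/C(CC(=O)[C@@H](C(C)C)CC(OC)OC)=C/C(=O)/C=C(\C)CC/C=C(/C)I | intermediate
21 | methyl (2E,5E,9Z)-2-[(3R)-2,5-dioxo-3-(propan-2-yl)pentyl]-10-iodo-6-methyl-4-oxoundeca-2,5,9-trienoate | COC(=O)/C(CC(=O)[C@@H](C(C)C)CC=O)=C/C(=O)/C=C(\C)CC/C=C(/C)I | intermediate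
22 | methyl (1E,4E,8Z,12R)-10-hydroxy-5,9-dimethyl-3,13-dioxo-12-(propan-2-yl)cyclotetradeca-1,4,8-triene-1-carboxylate (C10 epimers) | COC(=O)/C1=C/C(=O)/C=C(\C)CC/C=C(/C)C(O)C[C@H](C(C)C)C(=O)C1 | intermediate
23 | methyl sarcoate, methyl (1E,4E,8Z,12R)-5,9-dimethyl-3,10,13-trioxo-12-(propan-2-yl)cyclotetradeca-1,4,8-triene-1-carboxylate | COC(=O)/C1=C/C(=O)/C=C(\C)CC/C=C(/C)C(=O)C[C@H](C(C)C)C(=O)C1 | target

**Step count**
Total: 16 steps. Longest linear sequence: 13 steps (geranyl acetate 8 to 23, steps 4 to 16).

**Steps most likely to fail**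

Step 12 (three-component union). What may go wrong: a second Michael addition of the mono-adduct nitronate to 7; Henry addition of the nitronate to the glyoxal aldehyde; oligomerisation or hydration of the glyoxal before it is olefinated; base-induced loss of nitrous acid across C13–C14 once the 4-oxo-enoate exists; erosion of the C1=C2 geometry.
Fallback (sets out from 17 and 4, returns at 19): the C13–C14 bond would be made by allylic substitution instead of conjugate addition to a phosphonate. The glyoxal 17 would undergo a Morita–Baylis–Hillman reaction with methyl acrylate (DABCO) at its aldehyde to give methyl (5E,9Z)-3-hydroxy-10-iodo-6-methyl-2-methylidene-4-oxoundeca-5,9-dienoate F1. Acetylation (Ac2O, pyridine) would give methyl (5E,9Z)-3-acetoxy-10-iodo-6-methyl-2-methylidene-4-oxoundeca-5,9-dienoate F2. The nitronate of 4 (DBU, THF, 0 °C) would then add to the methylidene carbon and expel acetate (addition–elimination, SN2′). This forms C13–C14 and moves the alkene to C1=C2 with the ester trans to the C3 acyl group, giving 19.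

Step 13 (Nef reaction). What may go wrong: nitrosation of the doubly activated C14 methylene once the ketone has formed; migration of the C1=C2 alkene toward C13; slow nitronate formation at the hindered C13, allowing decomposition of the 4-oxo-enoate.
Fallback (sets out from 18, returns at 20): the Nef reaction would be moved ahead of the olefination so that the 4-oxo-enoate never meets Nef conditions. Step 12 would be stopped after the Michael stage and 18 isolated. Its nitronate (NaOMe, MeOH) would be treated with buffered aqueous TiCl3/NH4OAc (McMurry variant of the Nef reaction) to give methyl (5R)-2-(diethoxyphosphoryl)-7,7-dimethoxy-4-oxo-5-(propan-2-yl)heptanoate F3. F3 would then be olefinated with 17 (LiCl, i-Pr2NEt, MeCN, 0 °C) to give 20 directly; the weak amine base is chosen because C12 is then α to a ketone.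

Step 15 (macrocyclisation). What may go wrong: oligomerisation in place of ring closure; reduction of the 4-oxo-enoate by divalent chromium; aldol-type closure of the γ-keto aldehyde; partial loss of the vinyl geometry.
Fallback (sets out from 3, returns at 23): the ring would be closed at the same C9–C10 bond by a palladium-catalysed ketone synthesis that needs no reducing metal, with C10 carried as a thioester instead of an acetal.
- Pinnick oxidation of 3 would give (R)-4-methyl-3-(nitromethyl)pentanoic acid F4.
- Coupling with EtSH (carbodiimide, DMAP) would give S-ethyl (R)-4-methyl-3-(nitromethyl)pentanethioate F5.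
- Under the conditions of step 12, F5 and 7 would give the non-isolated Michael adduct methyl (5R)-2-(diethoxyphosphoryl)-7-(ethylsulfanyl)-4-nitro-7-oxo-5-(propan-2-yl)heptanoate F6. Olefination of 17 would then give methyl (2E,5E,9Z)-2-[(3R)-5-(ethylsulfanyl)-2-nitro-5-oxo-3-(propan-2-yl)pentyl]-10-iodo-6-methyl-4-oxoundeca-2,5,9-trienoate F7.
- The Nef conditions of step 13 would give methyl (2E,5E,9Z)-2-[(3R)-5-(ethylsulfanyl)-2,5-dioxo-3-(propan-2-yl)pentyl]-10-iodo-6-methyl-4-oxoundeca-2,5,9-trienoate F8.
- Iodine–tin exchange (Me3SnSnMe3, Pd(PPh3)4, toluene, 60 °C) would give methyl (2E,5E,9Z)-2-[(3R)-5-(ethylsulfanyl)-2,5-dioxo-3-(propan-2-yl)pentyl]-6-methyl-4-oxo-10-(trimethylstannyl)undeca-2,5,9-trienoate F9.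
- Liebeskind–Srogl coupling under high dilution (Pd2(dba)3, tri(2-furyl)phosphine, CuTC (copper thiophene-2-carboxylate, monovalent copper), THF, 50 °C) would join C9 to the thioester carbon with retention of the Z geometry and give 23 directly, without the final oxidation.

**Further compounds**
F1 | step 12 | methyl (5E,9Z)-3-hydroxy-10-iodo-6-methyl-2-methylidene-4-oxoundeca-5,9-dienoate (racemic) | C=C(C(=O)OC)C(O)C(=O)/C=C(\C)CC/C=C(/C)I
F2 | step 12 | methyl (5E,9Z)-3-acetoxy-10-iodo-6-methyl-2-methylidene-4-oxoundeca-5,9-dienoate (racemic) | C=C(C(=O)OC)C(OC(C)=O)C(=O)/C=C(\C)CC/C=C(/C)I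
F3 | step 13 | methyl (5R)-2-(diethoxyphosphoryl)-7,7-dimethoxy-4-oxo-5-(propan-2-yl)heptanoate | COC(=O)C(P(=O)(OCC)OCC)CC(=O)[C@@H](C(C)C)CC(OC)OC
F4 | step 15 | (R)-4-methyl-3-(nitromethyl)pentanoic acid | OC(=O)C[C@H](C(C)C)C[N+](=O)[O-]
F5 | step 15 | S-ethyl (R)-4-methyl-3-(nitromethyl)pentanethioate | CCSC(=O)C[C@H](C(C)C)C[N+](=O)[O-]
F6 | step 15 | methyl (5R)-2-(diethoxyphosphoryl)-7-(ethylsulfanyl)-4-nitro-7-oxo-5-(propan-2-yl)heptanoate | COC(=O)C(P(=O)(OCC)OCC)CC([N+](=O)[O-])[C@@H](C(C)C)CC(=O)SCC
F7 | step 15 | methyl (2E,5E,9Z)-2-[(3R)-5-(ethylsulfanyl)-2-nitro-5-oxo-3-(propan-2-yl)pentyl]-10-iodo-6-methyl-4-oxoundeca-2,5,9-trienoate | COC(=O)/C(CC([N+](=O)[O-])[C@@H](C(C)C)CC(=O)SCC)=C/C(=O)/C=C(\C)CC/C=C(/C)I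
F8 | step 15 | methyl (2E,5E,9Z)-2-[(3R)-5-(ethylsulfanyl)-2,5-dioxo-3-(propan-2-yl)pentyl]-10-iodo-6-methyl-4-oxoundeca-2,5,9-trienoate | COC(=O)/C(CC(=O)[C@@H](C(C)C)CC(=O)SCC)=C/C(=O)/C=C(\C)CC/C=C(/C)I
F9 | step 15 | methyl (2E,5E,9Z)-2-[(3R)-5-(ethylsulfanyl)-2,5-dioxo-3-(propan-2-yl)pentyl]-6-methyl-4-oxo-10-(trimethylstannyl)undeca-2,5,9-trienoate | COC(=O)/C(CC(=O)[C@@H](C(C)C)CC(=O)SCC)=C/C(=O)/C=C(\C)CC/C=C(/C)[Sn](C)(C)C
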